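**Assumptions**
- The target has no stereocentres, so "single enantiomer" does not apply and no stereochemistry needs to be set.
- Methyl 2,4-dihydroxy-6-pentylbenzoate (methyl olivetolate) is taken as commercially available, as is olivetol.
- Only substrates, intermediates and the target are numbered. Reagents are listed with SMILES in the reagent field.

**Retrosynthesis**
1. The target comes from a final Pinnick oxidation of a salicylaldehyde. Carrying ring B's CO2H as CHO keeps it distinct from ring A's methyl ester.
2. That aldehyde comes from BCl3 cleavage of the ring-B 2-OMe (ortho to CHO) and the ring-A 4-OBn in one pot.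
3. The diaryl ether C–O bond is made by a Cu-catalysed Ullmann coupling of ring-A phenol **2** with ring-B aryl iodide **6**.
4. Both benzene rings are pre-formed, so no ring construction is needed. Ring A comes from methyl olivetolate by selective 4-O-benzylation. Ring B comes from olivetol by O-methylation, iodination and Vilsmeier formylation.

**Route**

**Step 1**
Reactants: **1** methyl 2,4-dihydroxy-6-pentylbenzoate
Product: **2** methyl 4-(benzyloxy)-2-hydroxy-6-pentylbenzoate
Conditions: BnBr, K2CO3, acetone, 56 °C
Reagents that add atoms: benzyl bromide, BrCc1ccccc1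
Why: Williamson etherification is selective for the 4-OH because the 2-OH is locked in a hydrogen bond to the ester and is less acidic. This leaves the 2-OH free as the nucleophile for the coupling. No stereocentre forms.

**Step 2**
Reactants: **3** olivetol (5-pentylbenzene-1,3-diol)
Product: **4** 1,3-dimethoxy-5-pentylbenzene
Conditions: MeI, K2CO3, acetone, reflux
Reagents that add atoms: iodomethane, CI
Why: Exhaustive Williamson O-methylation of both phenols, so no selectivity is needed. No stereocentre forms.

**Step 3**
Reactants: **4**
Product: **5** 1-iodo-2,4-dimethoxy-6-pentylbenzene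
Conditions: NIS, MeCN, cat. TFA, 0 °C → 25 °C
Reagents that add atoms: N-iodosuccinimide, O=C1CCC(=O)N1I
Why: Electrophilic aromatic iodination goes to the position that is ortho to one OMe and the pentyl group and para to the other OMe. That is favoured over the site sandwiched between the two OMe groups, as in 3,5-dimethoxytoluene. No stereocentre forms.

**Step 4**
Reactants: **5**
Product: **6** 5-iodo-2,4-dimethoxy-6-pentylbenzaldehyde
Conditions: POCl3, DMF, 0 → 60 °C; then aq. NaOAc, 25 °C
Reagents that add atoms: DMF, CN(C)C=O (source of the CHO carbon); water, O (aldehyde oxygen on hydrolysis)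
Why: The Vilsmeier–Haack formylation occurs at the only remaining position that is ortho to OMe and pentyl and para to the second OMe. This gives the ring-B pattern CHO / OMe / H / OMe / I / pentyl. No stereocentre forms.

**Step 5**
Reactants: **2** (1.0 equiv), **6** (1.3 equiv)
Product: **7** methyl 4-(benzyloxy)-2-(3-formyl-4,6-dimethoxy-2-pentylphenoxy)-6-pentylbenzoate
Conditions: CuI (20 mol%), picolinic acid (40 mol%), K3PO4, DMSO, 100 °C, 24 h
Reagents that add atoms: none
Why: Ullmann-type Cu-catalysed O-arylation with a picolinic acid ligand is the method suited to tri-ortho-substituted diaryl ethers. The aldehyde has no α-hydrogens, and the benzyl ether and methyl ester survive. No stereocentre forms.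

**Step 6**
Reactants: **7**
Product: **8** methyl 4-hydroxy-2-(3-formyl-4-hydroxy-6-methoxy-2-pentylphenoxy)-6-pentylbenzoate
Conditions: BCl3, pentamethylbenzene, CH2Cl2, −78 → 0 °C; aq. NaHCO3 quench
Reagents that add atoms: none
Why: BCl3 chelates the aldehyde oxygen and the adjacent 2-OMe, so this ether is cleaved selectively; the 4-OMe has no chelating group and stays. BCl3 also cleaves the ring-A benzyl ether, with pentamethylbenzene trapping the benzyl cation. The methyl ester and diaryl ether are retained. No stereocentre forms.

**Step 7**
Reactants: **8**
Product: **9** epiphorellic acid 1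
Conditions: NaClO2, NaH2PO4, 2-methyl-2-butene, t-BuOH/H2O, 25 °C
Reagents that add atoms: sodium chlorite, [Na+].[O-]Cl=O (supplies the added oxygen)
Why: Pinnick oxidation converts the chelated salicylaldehyde to the acid. The alkene scavenges HOCl, which protects the electron-rich phenols from chlorination, and the ester is untouched. No stereocentre forms, and the product matches the target SMILES.

**Compound list**

| No. | Name | SMILES | Role |
|---|---|---|---|
| 1 | methyl 2,4-dihydroxy-6-pentylbenzoate | CCCCCc1cc(O)cc(O)c1C(=O)OC | starting material |
| 2 | methyl 4-(benzyloxy)-2-hydroxy-6-pentylbenzoate | CCCCCc1cc(OCc2ccccc2)cc(O)c1C(=O)OC | intermediate |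
| 3 | olivetol | CCCCCc1cc(O)cc(O)c1 | starting material |
| 4 | 1,3-dimethoxy-5-pentylbenzene | CCCCCc1cc(OC)cc(OC)c1 | intermediate |
| 5 | 1-iodo-2,4-dimethoxy-6-pentylbenzene | CCCCCc1cc(OC)cc(OC)c1I | intermediate |
| 6 | 5-iodo-2,4-dimethoxy-6-pentylbenzaldehyde | CCCCCc1c(C=O)c(OC)cc(OC)c1I | intermediate |
| 7 | methyl 4-(benzyloxy)-2-(3-formyl-4,6-dimethoxy-2-pentylphenoxy)-6-pentylbenzoate | CCCCCc1cc(OCc2ccccc2)cc(Oc2c(CCCCC)c(C=O)c(OC)cc2OC)c1C(=O)OC | intermediate |
| 8 | methyl 4-hydroxy-2-(3-formyl-4-hydroxy-6-methoxy-2-pentylphenoxy)-6-pentylbenzoate | CCCCCc1cc(O)cc(Oc2c(CCCCC)c(C=O)c(O)cc2OC)c1C(=O)OC | intermediate |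
| 9 | epiphorellic acid 1 | CCCCCc1cc(O)cc(Oc2c(OC)cc(O)c(C(=O)O)c2CCCCC)c1C(=O)OC | target |

**Totals**
- Total steps: 7.
- Longest linear sequence: 6 steps (olivetol → 4 → 5 → 6 → 7 → 8 → 9).

**Three steps most likely to fail**
1. **Step 5, Ullmann coupling.** The aryl iodide is electron-rich and flanked by OMe and pentyl, and the phenol is hindered. Fallback: convert the aryl iodide to a diaryliodonium salt, with the aldehyde protected as its dimethyl acetal, and arylate the phenoxide of **2** under metal-free conditions.
2. **Step 6, BCl3 selectivity.** The 2-OMe may not be cleaved cleanly against the 4-OMe and the ester. Fallback: build ring B with a 4-OMe/2-OBn pattern from 2,4-dihydroxy-6-pentylbenzaldehyde (regioselective 4-O-methylation, then 2-O-benzylation). Then do the Pinnick oxidation first and finish with H2, Pd/C hydrogenolysis of both benzyl groups.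
3. **Step 3, iodination regiochemistry.** A mixture with the 2-iodo isomer (iodine between the two OMe groups) is possible. Fallback: formylate first, then brominate 2,4-dimethoxy-6-pentylbenzaldehyde, where the 2-OMe directs para to C5 and the CHO disfavours C3. Couple the resulting aryl bromide with **2** using Pd/tBuBrettPhos C–O coupling instead of Cu.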